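**Retrosynthetic overview**
1. Target ⇒ its phenol acetate; the C10–Br/C11–OH pair comes from SN2 bromide opening of a (10S,11S)-epoxide, made from the E-10,11-olefin by reagent-controlled epoxidation.
2. Cyclohexene (C2–C7 bond, C6–Br) ⇒ transannular bromonium–olefin cyclisation of a 20-membered triene macrolide (second ring; macrocycle contracts to 16-membered).
3. Macrolide (C15–O bond, C14–Br) ⇒ catalytic asymmetric bromonium-induced macrolactonisation of open-chain 4-acetoxy-3-geranylgeranylbenzoic acid at its terminal olefin (first ring; sets C14).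
4. Seco acid ⇒ 4-hydroxy-3-iodobenzoic acid + geranylgeranyl bromide (Cu-catalysed aryl–allyl coupling); bromide from geranylgeraniol.
5. Ring order: macrolactone, then carbocycle. Stereocontrol: C14 by catalyst, C6/C7 by the macrocycle, C10/C11 by reagent.

Assumption: all-E geranylgeraniol is commercial; locants are those of the geranylgeranyl chain (C1 = benzylic CH2, C15 = CMe2–O), in which the target is 6S,7S,10R,11S,14R; if (DHQD)2PHAL gives the 14S sense in step 3, (DHQ)2PHAL is used instead.

Step 1
Reactants: 1 (2E,6E,10E)-geranylgeraniol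
Product: 2 (2E,6E,10E)-geranylgeranyl bromide
Conditions: PBr3 (0.4 equiv), Et2O, −10 °C, 30 min; used crude
Reagents that add atoms: phosphorus tribromide BrP(Br)Br
Why: SN2 bromination of the primary allylic alcohol via its phosphite ester at low temperature proceeds without allylic transposition, so the 2E geometry is kept and no stereocentre is involved.

Step 2
Reactants: 2 (2E,6E,10E)-geranylgeranyl bromide; 3 4-hydroxy-3-iodobenzoic acid
Product: 6 4-acetoxy-3-[(2E,6E,10E)-geranylgeranyl]benzoic acid, via chloromagnesium aryl Grignard 4 (not isolated), via bis(chloromagnesium) salt of the coupled hydroxy acid 5 (not isolated)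
Conditions: 3, MeMgCl (2.0 equiv), LiCl, THF, −20 °C; iPrMgCl·LiCl (1.1 equiv), −20 → 25 °C; Li2CuCl4 (5 mol %), 2 (0.9 equiv), −20 → 0 °C; Ac2O (1.3 equiv), 0 °C; 1 M HCl work-up
Reagents that add atoms: acetic anhydride CC(=O)OC(C)=O
Why: Protecting-group-free iodine–magnesium exchange on the bis-magnesium salt (Knochel type) and Cu-catalysed SN2 (α) allylic substitution give the ortho-geranylgeranyl phenolate with the 2E olefin intact, and Ac2O then acetylates the phenolate in preference to the carboxylate; no stereocentre is formed.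

Step 3
Reactants: 6 4-acetoxy-3-[(2E,6E,10E)-geranylgeranyl]benzoic acid
Product: 7 (14R)-14-bromo macrolide (20-membered lactone closed from the benzoate C=O to O–C15; 2E,6E,10E triene; aryl acetate)
Conditions: NBS (1.05 equiv), (DHQD)2PHAL (20 mol %), CH2Cl2–hexane 1:1, −30 °C; slow addition of 6 (syringe pump, final 1 mM)
Reagents that add atoms: N-bromosuccinimide O=C1CCC(=O)N1Br
Why: Proposed new method: NBS held in the cinchona-dimer cleft transfers Br+ to one face of the terminal, least hindered 14,15-olefin in concert with Markovnikov attack of the quinuclidinium-bound carboxylate at tertiary C15 (nucleophile-assisted bromofunctionalisation without a free bromonium ion, hence no polyene carbocyclisation or Br+ scrambling), high dilution makes the 20-membered closure unimolecular and the catalyst sets C14 (R); the closest known reactions are (DHQD)2PHAL-catalysed intermolecular bromoesterification of unfunctionalised olefins with benzoic acids and NBS, catalytic asymmetric bromolactonisation and phenylseleno-macrolactonisation.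

Step 4
Reactants: 7 (14R)-14-bromo macrolide
Product: 8 (6S,7S,14R)-6,14-dibromo macrolide (new C2–C7 bond; cyclohexene with tetrasubstituted C2=C3; 10E olefin; 16-membered lactone; aryl acetate)
Conditions: TBCO (1.05 equiv), MeNO2, −20 → 0 °C, 2 mM
Reagents that add atoms: 2,4,4,6-tetrabromocyclohexa-2,5-dienone O=C1C(Br)=CC(Br)(Br)C=C1Br
Why: Bromonium-induced transannular cation–olefin (ene-type) cyclisation: Br+ adds to the exposed face of the 6,7-olefin, C2 attacks C7 anti through a chair-like transition state whose face is chosen by the macrocycle (C14 stereocentre, rigid meta-bridged arene), anti addition across the E-olefin fixes 6S,7S, and E1 loss of the C2 proton gives the most substituted C2=C3 olefin.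

Step 5
Reactants: 8 (6S,7S,14R)-6,14-dibromo macrolide
Product: 9 (6S,7S,10S,11S,14R)-10,11-epoxide of 8
Conditions: ent-Shi ketone (L-fructose-derived, 1.0 equiv, recovered), Oxone, NaHCO3 (pH ≈ 8), Na2EDTA, MeCN–DMM–H2O, 0 °C
Reagents that add atoms: Oxone (potassium peroxymonosulfate) [K+].[O-]S(=O)(=O)OO
Why: Shi asymmetric epoxidation: the bulky chiral dioxirane reacts through its spiro transition state with the unhindered E-trisubstituted 10,11-olefin and not with the neopentyl tetrasubstituted ring olefin, and the ent-ketone delivers oxygen to the face giving the (10S,11S)-epoxide by reagent control (pH 8 keeps the aryl acetate).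

Step 6
Reactants: 9 (6S,7S,10S,11S,14R)-10,11-epoxide
Product: 10 (6S,7S,10R,11S,14R)-6,10,14-tribromo-11-hydroxy macrolide aryl acetate (O-acetyl target)
Conditions: Li2NiBr4 (2 equiv, 0.4 M in THF), THF, 0 °C → rt; H2O work-up
Reagents that add atoms: dilithium tetrabromonickelate [Li+].[Li+].Br[Ni-2](Br)(Br)Br
Why: Regioselective SN2 epoxide opening by soft bromide (Dawe's reagent) at the less substituted C10 with inversion gives the 10R bromide while C11 keeps its oxygen and configuration (11S), and the neopentyl-type secondary bromides at C6 and C14 do not exchange.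

Step 7
Reactants: 10 (6S,7S,10R,11S,14R)-tribromo hydroxy macrolide aryl acetate
Product: 11 target CNP0153321.1 (free phenol)
Conditions: N2H4·HOAc (1.5 equiv), DMF, 0 °C → rt, 30 min
Reagents that add atoms: none
Why: Chemoselective hydrazinolysis of the activated aryl acetate under near-neutral conditions leaves the hindered tertiary benzoate lactone, the bromohydrin (no alkoxide, so no epoxide re-closure) and all stereocentres untouched.

**Compound list**
1 | (2E,6E,10E)-geranylgeraniol | CC(C)=CCC/C(C)=C/CC/C(C)=C/CC/C(C)=C/CO | starting material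
2 | (2E,6E,10E)-geranylgeranyl bromide | CC(C)=CCC/C(C)=C/CC/C(C)=C/CC/C(C)=C/CBr | intermediate
3 | 4-hydroxy-3-iodobenzoic acid | OC(=O)c1ccc(O)c(I)c1 | starting material
4 | chloromagnesium aryl Grignard (O-, CO2- and C3-magnesiated 3) | Cl[Mg]Oc1ccc(cc1[Mg]Cl)C(=O)O[Mg]Cl | intermediate
5 | bis(chloromagnesium) salt of 3-geranylgeranyl-4-hydroxybenzoic acid | CC(C)=CCC/C(C)=C/CC/C(C)=C/CC/C(C)=C/Cc1cc(ccc1O[Mg]Cl)C(=O)O[Mg]Cl | intermediate
6 | 4-acetoxy-3-[(2E,6E,10E)-geranylgeranyl]benzoic acid | CC(C)=CCC/C(C)=C/CC/C(C)=C/CC/C(C)=C/Cc1cc(ccc1OC(C)=O)C(=O)O | intermediate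
7 | (14R)-14-bromo 20-membered macrolide, lactone O on C15, 2E,6E,10E triene, aryl acetate | O=C1OC(C)(C)[C@H](Br)CC/C(C)=C/CC/C(C)=C/CC/C(C)=C/Cc2cc1ccc2OC(C)=O | intermediate
8 | (6S,7S,14R)-6,14-dibromo 16-membered macrolide with C2=C3 cyclohexene and 10E olefin, aryl acetate | CC1=C2Cc3cc(ccc3OC(C)=O)C(=O)OC(C)(C)[C@H](Br)CC/C(C)=C/CC[C@]2(C)[C@@H](Br)CC1 | intermediate
9 | (6S,7S,10S,11S,14R)-10,11-epoxide of 8 | CC1=C2Cc3cc(ccc3OC(C)=O)C(=O)OC(C)(C)[C@H](Br)CC[C@]4(C)O[C@H]4CC[C@]2(C)[C@@H](Br)CC1 | intermediate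
10 | (6S,7S,10R,11S,14R)-6,10,14-tribromo-11-hydroxy macrolide aryl acetate | CC1=C2Cc3cc(ccc3OC(C)=O)C(=O)OC(C)(C)[C@H](Br)CC[C@](C)(O)[C@H](Br)CC[C@]2(C)[C@@H](Br)CC1 | intermediate
11 | CNP0153321.1, (6S,7S,10R,11S,14R)-6,10,14-tribromo-11-hydroxy macrolide, free phenol | CC1=C2Cc3cc(ccc3O)C(=O)OC(C)(C)[C@H](Br)CC[C@](C)(O)[C@H](Br)CC[C@]2(C)[C@@H](Br)CC1 | target

**Step count and risks**
Total steps: 7. Longest linear sequence: 7 (1 → 11).

Steps most likely to fail:

(i) Step 3. A bromonium macrolactonisation of this kind is unprecedented. The carboxylate may also capture a 10,11-bromonium (16-membered isomer), and the ee on an unactivated prenyl terminus is uncertain. Fallback: from 6 the ring is closed without chiral catalyst (NBS added to the Bu4N salt of 6, MeCN, 1 mM, −20 °C; the coiled chain in the polar medium exposes the terminal olefin). This gives 7 as a racemate together with the (14S)-enantiomer of 7 F1. The racemate is carried through step 4 to 8 and the enantiomer of 8 F2. The reagent-controlled epoxidation of step 5 then gives 9 and the diastereomeric (6R,7R,10S,11S,14S)-epoxide F3, which is removed by chromatography. The route is rejoined at 9; this is resolution in place of asymmetric catalysis, at the cost of half the material.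

(ii) Step 4. Nothing secures initiation at the 6,7-olefin over the 10,11-olefin, and the facial choice and the position of the new double bond rest on substrate control. Fallback: from 7 the 10,11-olefin is functionalised first. Epoxidation under the step 5 conditions at partial conversion gives, after separation from the 6,7-isomer and recovered 7, the (10S,11S)-10,11-epoxide of 7 F4. Li2NiBr4 opens it to the (10R,11S)-bromohydrin of 7 F5, and TESOTf/2,6-lutidine gives the C11 triethylsilyl ether F6. Now only the 6,7-bromonium has a productive partner (the 2,3-olefin), and the silylated C11 oxygen cannot form a tetrahydropyran. TBCO in MeNO2 therefore gives the cyclised silyl ether F7, and HF·pyridine in THF removes the silyl group to give 10, where the route is rejoined.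

(iii) Step 5. The dioxirane may also attack the electron-rich tetrasubstituted C2=C3 olefin. Fallback: from 8 an osmium-based dihydroxylation, which ignores hindered tetrasubstituted olefins (K2OsO2(OH)4 cat., (DHQ)2PHAL, NMO, acetone–H2O, 0 °C), gives the (10S,11S)-10,11-diol F8. MeC(OMe)3/PPTS converts it to the cyclic orthoacetate F9. AcBr opens the derived acetoxonium ion to the (10R)-bromo 11-acetate F10; the regioisomeric bromo acetate converges in the next operation. K2CO3/MeOH cleaves both acetates and the C11 alkoxide closes the (10S,11S)-epoxide with free phenol F11 (net retention, Kolb–Sharpless). Li2NiBr4 as in step 6 then gives 11 directly.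

**Further compounds**
F1 | step 3 | (14S)-enantiomer of macrolide 7 | O=C1OC(C)(C)[C@@H](Br)CC/C(C)=C/CC/C(C)=C/CC/C(C)=C/Cc2cc1ccc2OC(C)=O
F2 | step 3 | (6R,7R,14S)-enantiomer of 8 | CC1=C2Cc3cc(ccc3OC(C)=O)C(=O)OC(C)(C)[C@@H](Br)CC/C(C)=C/CC[C@@]2(C)[C@H](Br)CC1
F3 | step 3 | (6R,7R,10S,11S,14S)-epoxide, diastereomer of 9 | CC1=C2Cc3cc(ccc3OC(C)=O)C(=O)OC(C)(C)[C@@H](Br)CC[C@]4(C)O[C@H]4CC[C@@]2(C)[C@H](Br)CC1
F4 | step 4 | (10S,11S,14R)-10,11-epoxide of macrolide 7 | O=C1OC(C)(C)[C@H](Br)CC[C@]3(C)O[C@H]3CC/C(C)=C/CC/C(C)=C/Cc2cc1ccc2OC(C)=O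
F5 | step 4 | (10R,11S,14R)-10,14-dibromo-11-hydroxy 20-membered macrolide | O=C1OC(C)(C)[C@H](Br)CC[C@](C)(O)[C@H](Br)CC/C(C)=C/CC/C(C)=C/Cc2cc1ccc2OC(C)=O
F6 | step 4 | C11 triethylsilyl ether of F5 | O=C1OC(C)(C)[C@H](Br)CC[C@](C)(O[Si](CC)(CC)CC)[C@H](Br)CC/C(C)=C/CC/C(C)=C/Cc2cc1ccc2OC(C)=O
F7 | step 4 | C11 triethylsilyl ether of 10 | CC1=C2Cc3cc(ccc3OC(C)=O)C(=O)OC(C)(C)[C@H](Br)CC[C@](C)(O[Si](CC)(CC)CC)[C@H](Br)CC[C@]2(C)[C@@H](Br)CC1
F8 | step 5 | (6S,7S,10S,11S,14R)-10,11-diol of 8 | CC1=C2Cc3cc(ccc3OC(C)=O)C(=O)OC(C)(C)[C@H](Br)CC[C@](C)(O)[C@@H](O)CC[C@]2(C)[C@@H](Br)CC1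
F9 | step 5 | cyclic methyl orthoacetate of F8 | CC1=C2Cc3cc(ccc3OC(C)=O)C(=O)OC(C)(C)[C@H](Br)CC[C@]4(C)OC(C)(OC)O[C@H]4CC[C@]2(C)[C@@H](Br)CC1
F10 | step 5 | (10R)-bromo 11-acetate (11-O-acetyl-10) | CC1=C2Cc3cc(ccc3OC(C)=O)C(=O)OC(C)(C)[C@H](Br)CC[C@](C)(OC(C)=O)[C@H](Br)CC[C@]2(C)[C@@H](Br)CC1
F11 | step 5 | (6S,7S,10S,11S,14R)-10,11-epoxide with free phenol (deacetyl-9) | CC1=C2Cc3cc(ccc3O)C(=O)OC(C)(C)[C@H](Br)CC[C@]4(C)O[C@H]4CC[C@]2(C)[C@@H](Br)CC1
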